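## Structural features

The target is a 2,4-disubstituted chroman (flavan numbering O1, C2, C3, C4, C4a–C8a) fused to a fully differentiated phloroglucinol ring A. Ring A carries a free hydroxyl at C5, a methoxy group at C7 and an (E)-4-hydroxycinnamoyl ketone at C8. C2 (R) bears a 4-hydroxyphenyl group (ring B) and C4 (S) bears a (2R)-2-hydroxy-4-(4-hydroxyphenyl)butyl chain (ring C at its end). C2 and C4 stand 1,3 across the pyran ring with their substituents trans, and C4 and the chain carbinol C2' again stand 1,3, so that C2–C3–C4–C1'–C2' read as an open chain is a 3-aryl-1,5-diol. The trans arrangement is not the thermodynamically preferred one for such a chroman, and the C2–O1 bond is a 4-oxygenated benzylic aryl ether that can ionise under acid or open through a quinone methide under base, so C2 can epimerise in any late step. The chalcone is a Michael acceptor and a reducible olefin, and four phenols and one secondary alcohol must be carried masked. The real difficulties are the ring-A pattern (where C6 and C8 cannot be told apart by electrophilic substitution), the C2' carbinol (flanked by two methylene groups and out of reach of ring control) and the kinetic 2,4-trans relationship. The key step exploits the fact that O1 on C8a and the acyl group on C8 are neighbours, with the C7 methoxy group beside C8: a C8–C8a aryne can accept the C2 oxygen at C8a and the cinnamoyl electrophile at C8 in one operation.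

## Logic of the disconnections

22 to 21: only five O–Si bonds are cut. All phenols and the chain carbinol are masked as silyl ethers so that one fluoride treatment ends the synthesis. The forward step must be buffered so that neither the C2–O1 bond nor the enone is disturbed.

21 to 17 and 18: the O1–C8a bond and the C8–carbonyl bond are cut. This removes the pyran ring and the most hindered substituent of ring A together and turns a hexasubstituted arene into a pentasubstituted aryl bromide plus an intact cinnamoyl unit. The C2 configuration is carried by a carbinol whose C–O bond stays intact. The forward step, which runs through 19 and 20, needs a single aryne regioisomer, a single free hydroxyl and clean 1,2-acylation of a doubly ortho-substituted aryllithium.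

17 to 16: the C2–H bond is cut (carbinol back to aryl ketone). The ketone serves as the latent C2 hydroxyl, so the C2' oxygen can be silylated earlier without competition, and an aryl alkyl ketone is the best case for catalyst-controlled reduction. The forward step must override any bias from C4.

16 to 15: no skeletal bond is cut; the saturated C3'–C4' link is read back as a triple bond (four C–H bonds removed). With an alkyne beside C2' the carbinol becomes a propargylic one, which can be assembled from an aldehyde and a terminal alkyne used one-to-one. The forward step must saturate the triple bond without touching the aryl bromide or the aryl ketone.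

15 to 14: the O–Si bond at C2' is cut. The silyl group is placed while C2 is still a ketone, so the two oxygens are told apart without effort. The forward step is routine.

14 to 9 and 12: the C2'–C3' bond is cut. A ketone at C2' of the saturated chain would have two methylene flanks and could not be reduced selectively, so the carbinol is made in the C–C bond-forming event itself, through 13. The forward step needs catalyst-controlled facial selectivity on an aldehyde without α-branching and must leave the aryl ketone alone.

9 to 5 and 8: the C3–C4 bond is cut. One conjugate addition sets C4 and delivers the two arms already differentiated as aldehyde (C2') and aryl ketone (C2), so no decarboxylation or redox adjustment is needed. The forward step needs facial control at the β-carbon of a doubly ortho-substituted enal.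

5 to 3, 3 to 2, 2 to 1: the C4=C1' olefin (through 4), the O–Si bond and the O–CH3 bond ortho to the formyl group are cut in turn. The ring-A pattern (bromine and oxygen flanking the carbon that becomes C4a, methoxy para) is fixed by 1 itself. The forward demethylation must touch only the ortho methoxy group.

8 to 7 to 6; 12 to 11 to 10; 18 to 11: rings B and C and the cinnamoyl unit are traced to two simple 4-hydroxyphenyl carbonyl compounds. 11 is shared by two branches. The forward steps are protection, enol silylation, one-carbon homologation to the alkyne and olefination.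

## Other disconnections considered

Alternative 1: The cut is C8–C8a, so ring A itself is made from a polyketide-like chain stored as the 2-pyranone A2. In the forward step Mg(OMe)2 in methanol would open the lactone of A2 to a magnesium-chelated triketo ester. The carbanion of the methylene group between the two ketone carbonyls would attack the ester carbonyl (the former lactone carbon), and loss of methoxide and enolisation would give the acylphloroglucinol A1 with the chalcone attached.
- In favour: the step is biomimetic and mild and needs no aryl halide and no cryogenic organolithium chemistry. Ring A and its acyl group are formed together, so on the placement of the cinnamoyl group next to C8a it is the equal of the chosen plan, and on operational simplicity of the key step it is the better.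
- Against: A1 has two free hydroxyls (C7 and C8a) bound to the same carbonyl, one to be methylated and one to be joined to C2. A1 carries the same silyl group on the C2 and C2' oxygens, so C2 cannot be unmasked alone. The O1–C2 bond would be made by displacement at a 4-alkoxybenzylic carbon, where ionisation competes and would favour the 2,4-cis isomer. A 2'-hydroxychalcone also equilibrates with the flavanone, and A2 is itself a long synthesis.
- Comparison: structurally A1 gains more than 21 does (a carbocycle and an aromatic system against one heterocycle and two bonds). Mechanistically it is a thermodynamically driven Claisen condensation against a kinetically controlled aryne capture. In step economy it loses, since several differentiation and ring-closure steps follow A1 whereas one deprotection follows 21.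

Alternative 2: The cut is O1–C2 at the lactone oxidation level, paid for by a strained C–C bond in the cyclobutanone A4. In the forward step one of the two equivalent phenols of A4 would add to the cyclobutanone carbonyl, and retro-Claisen cleavage toward the acyl-bearing carbon would release the strain and give the dihydrocoumarin A3.
- In favour: the step is strain-driven and mild, and the symmetrical ring A of A4 removes any choice between the phenols. C4 is set beforehand, which is equal to the chosen plan. C2' appears as an enone carbonyl with one alkenyl and one alkyl flank, a good substrate for catalyst-controlled reduction, so on the C2' problem it is at least the equal of the chosen plan, and better in that the C2' oxygen is already in place.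
- Against: C2 emerges as a lactone carbonyl. Ring B must be added and the anomeric oxygen removed through an oxocarbenium ion, which is expected to favour the 2,4-cis chroman. C8 is still unsubstituted, so the cinnamoyl group would come by late acylation with C6 and C8 both activated. The benzyl ether calls for a cleavage method compatible with the final chalcone.
- Comparison: structurally it reaches the bicyclic core with C4 and the chain quickly. Mechanistically it breaks a C–C bond where the chosen step makes a C–O and a C–C bond. In step economy the early gain is spent on C2 and C8, and these are the two issues the aryne step settles.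

Alternative 3: The cut removes ring A entirely (C5–C6, C7–C8, C4a–C5), leaving the dihydropyranyl diazoketone A6 and methoxyethyne A7. In the forward step photolysis of A6 would trigger a Wolff rearrangement to a ketene conjugated with the ring olefin. Cycloaddition with A7, four-electron ring opening, six-electron ring closure and tautomerisation would give the chroman A5.
- In favour: it is highly convergent and runs under neutral conditions without an aryl halide. The 5-hydroxy/7-methoxy pattern is fixed by the polarity of A7, and the C5 hydroxyl arrives free and distinct from the methoxy group, which is better than the chosen plan, where step 1 needs a selective demethylation. C2 is never ionised, which is equal to the chosen plan.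
- Against: A5 has hydrogen at C8, so the cinnamoyl group needs a further C–C bond-forming sequence with a C6/C8 choice. A6 is an acid-sensitive acyl enol ether with two stereocentres and a diazo group and is long to prepare. A7 is volatile and unstable.
- Comparison: structurally it creates more per step (three bonds and an arene). Mechanistically it is a pericyclic cascade against a polar aryne capture. In step economy it is longer before the key step and two to three steps longer after it, because the chosen step installs the acyl group in the same flask.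

Key step: step 14

Assumption: 2-bromo-4,6-dimethoxybenzaldehyde (1) is taken as a catalogue compound; its substitution pattern fixes the ring-A regiochemistry from the start.
Remark: the CIP label at C4 is S in 9, 14, 15, 16 and 22 but R in 17, 19, 20 and 21, and the label at C2' is S in 14 and 15 but R from 16 onwards. Only the ranking of the neighbouring groups changes; the spatial arrangement at both centres is the same throughout.

## Route

Step 1
Reactants: 1 2-bromo-4,6-dimethoxybenzaldehyde
Product: 2 2-bromo-6-hydroxy-4-methoxybenzaldehyde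
Conditions: BCl3 (1.5 equiv), CH2Cl2, −78 → 0 °C; aq work-up
Reagents that add atoms: none
Why: Chelation-controlled Lewis-acid ether cleavage: BCl3 binds the aldehyde oxygen and removes only the methyl group of the ortho methoxy group through a six-membered boron chelate, leaving the para methoxy group and the bromide untouched.

Step 2
Reactants: 2 2-bromo-6-hydroxy-4-methoxybenzaldehyde
Product: 3 2-bromo-4-methoxy-6-(triisopropylsilyloxy)benzaldehyde
Conditions: TIPSCl, imidazole, 4-(dimethylamino)pyridine (cat.), DMF, rt
Reagents that add atoms: triisopropylsilyl chloride, CC(C)[Si](Cl)(C(C)C)C(C)C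
Why: Silyl ether formation on a phenol; the triisopropylsilyl group survives all later bases and nucleophiles, leaves with fluoride at the end and is too bulky to direct lithiation to C6 in the key step.

Step 3
Reactants: 3 2-bromo-4-methoxy-6-(triisopropylsilyloxy)benzaldehyde
Product: 5 (E)-3-[2-bromo-4-methoxy-6-(triisopropylsilyloxy)phenyl]prop-2-enal, via vinyl dioxolane 4 (not isolated)
Conditions: (1,3-dioxolan-2-ylmethyl)triphenylphosphonium bromide, NaN(SiMe3)2, THF, 0 °C → rt; then 1 M HCl, THF, rt
Reagents that add atoms: (1,3-dioxolan-2-ylmethyl)triphenylphosphonium bromide, [Br-].C1COC(C[P+](c2ccccc2)(c2ccccc2)c2ccccc2)O1; water, O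
Why: Wittig olefination with a masked formylmethyl ylide followed by acetal hydrolysis; the masked ylide avoids the second homologation that a free formyl ylide would cause on the less hindered product, and the acid equilibrates the enal to the (E)-isomer.

Step 4
Reactants: 6 4'-hydroxyacetophenone
Product: 7 1-[4-(triisopropylsilyloxy)phenyl]ethan-1-one
Conditions: TIPSCl, imidazole, DMF, rt
Reagents that add atoms: triisopropylsilyl chloride, CC(C)[Si](Cl)(C(C)C)C(C)C
Why: Silyl ether formation on an unhindered phenol.

Step 5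
Reactants: 7 1-[4-(triisopropylsilyloxy)phenyl]ethan-1-one
Product: 8 trimethyl({1-[4-(triisopropylsilyloxy)phenyl]ethenyl}oxy)silane
Conditions: TMSOTf, Et3N, CH2Cl2, 0 °C
Reagents that add atoms: trimethylsilyl trifluoromethanesulfonate, C[Si](C)(C)OS(=O)(=O)C(F)(F)F
Why: Silyl enol ether formation by soft enolisation; the ketone has one enolisable position, so only one regioisomer can form.

Step 6
Reactants: 5 (E)-3-[2-bromo-4-methoxy-6-(triisopropylsilyloxy)phenyl]prop-2-enal; 8 trimethyl({1-[4-(triisopropylsilyloxy)phenyl]ethenyl}oxy)silane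
Product: 9 (3S)-3-[2-bromo-4-methoxy-6-(triisopropylsilyloxy)phenyl]-5-oxo-5-[4-(triisopropylsilyloxy)phenyl]pentanal
Conditions: 8 (2.5 equiv), (2R,5R)-5-benzyl-2-tert-butyl-3-methylimidazolidin-4-one (20 mol %), 2,4-dinitrobenzoic acid (20 mol %), t-BuOH/i-PrOH 5:1, −20 → 0 °C
Reagents that add atoms: none
Why: Iminium-catalysed Mukaiyama–Michael addition: the (E)-iminium ion of 5 is attacked at C4 by the unhindered CH2 terminus of 8 on the face opposite the benzyl group of the (2R,5R)-imidazolidinone, which by the usual shielding model should give (S) at C4. The two arms emerge already differentiated as aldehyde and aryl ketone.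

Step 7
Reactants: 10 4-hydroxybenzaldehyde
Product: 11 4-(triisopropylsilyloxy)benzaldehyde
Conditions: TIPSCl, imidazole, DMF, rt
Reagents that add atoms: triisopropylsilyl chloride, CC(C)[Si](Cl)(C(C)C)C(C)C
Why: Silyl ether formation on an unhindered phenol; 11 serves two branches.

Step 8
Reactants: 11 4-(triisopropylsilyloxy)benzaldehyde
Product: 12 (4-ethynylphenoxy)triisopropylsilane
Conditions: Me3SiCHN2, n-BuLi, THF, −78 °C; then 11, −78 °C → rt; aq NH4Cl
Reagents that add atoms: (trimethylsilyl)diazomethane, C[Si](C)(C)C=[N+]=[N-]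
Why: Colvin rearrangement: lithiated (trimethylsilyl)diazomethane adds to the aldehyde, Peterson-type loss of lithium trimethylsilanolate gives a diazoalkene, and loss of N2 with a 1,2-hydride shift of the alkylidene carbene gives the terminal alkyne. The aprotic, methanol-free conditions spare the aryl silyl ether.

Step 9
Reactants: 9 (3S)-3-[2-bromo-4-methoxy-6-(triisopropylsilyloxy)phenyl]-5-oxo-5-[4-(triisopropylsilyloxy)phenyl]pentanal; 12 (4-ethynylphenoxy)triisopropylsilane
Product: 14 (3S,5S)-3-[2-bromo-4-methoxy-6-(triisopropylsilyloxy)phenyl]-5-hydroxy-1,7-bis[4-(triisopropylsilyloxy)phenyl]hept-6-yn-1-one, via alkynyl(methyl)zinc 13 (not isolated)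
Conditions: 12 (2.8 equiv, excess recovered), Me2Zn (2.9 equiv), (R,R)-ProPhenol [2,6-bis{[(2R)-2-(hydroxydiphenylmethyl)pyrrolidin-1-yl]methyl}-4-methylphenol] (20 mol %), Ph3PO (40 mol %), toluene, 0 °C, 1 h; then 9, 4 °C; aq NH4Cl
Reagents that add atoms: dimethylzinc, C[Zn]C (zinc and methyl group of intermediate 13 only)
Why: Catalytic asymmetric zinc alkynylation of an aldehyde: Me2Zn metalates 12 to the alkynylzinc 13, and the dinuclear zinc–ProPhenol complex holds 13 and the aldehyde of 9 on neighbouring zinc centres and delivers the alkynyl group to one aldehyde face under catalyst control. The (R,R)-ligand is chosen on the working assumption that it gives (5S); the sense is to be confirmed by Mosher ester analysis of 14, and the (S,S)-ligand is equally available. The aryl ketone is far less electrophilic than the aldehyde and should not be attacked by the alkynylzinc at this temperature.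

Step 10
Reactants: 14 (3S,5S)-3-[2-bromo-4-methoxy-6-(triisopropylsilyloxy)phenyl]-5-hydroxy-1,7-bis[4-(triisopropylsilyloxy)phenyl]hept-6-yn-1-one
Product: 15 (3S,5S)-3-[2-bromo-4-methoxy-6-(triisopropylsilyloxy)phenyl]-5-(tert-butyldimethylsilyloxy)-1,7-bis[4-(triisopropylsilyloxy)phenyl]hept-6-yn-1-one
Conditions: TBSCl, imidazole, DMF, rt
Reagents that add atoms: tert-butyldimethylsilyl chloride, CC(C)(C)[Si](C)(C)Cl
Why: Silyl ether formation on the only free hydroxyl; the C2 oxygen is still a ketone, so the two carbinol oxygens are differentiated without a selectivity problem, and the silyl group blocks isomerisation or hydrogenolysis at C2' in the next step.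

Step 11
Reactants: 15 (3S,5S)-3-[2-bromo-4-methoxy-6-(triisopropylsilyloxy)phenyl]-5-(tert-butyldimethylsilyloxy)-1,7-bis[4-(triisopropylsilyloxy)phenyl]hept-6-yn-1-one
Product: 16 (3S,5R)-3-[2-bromo-4-methoxy-6-(triisopropylsilyloxy)phenyl]-5-(tert-butyldimethylsilyloxy)-1,7-bis[4-(triisopropylsilyloxy)phenyl]heptan-1-one
Conditions: H2 (1 atm), PtO2 (5 mol %), EtOAc, rt; stopped after uptake of 2 equiv H2
Reagents that add atoms: none
Why: Heterogeneous catalytic hydrogenation of the alkyne to the alkane through the cis-alkene; platinum is chosen because it cleaves aryl C–Br bonds far more slowly than palladium, and in neutral ethyl acetate the electron-rich aryl ketone and the silyl ethers should survive. No stereocentre is touched; the C2' descriptor changes only because the alkynyl group no longer outranks the other arm.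

Step 12
Reactants: 16 (3S,5R)-3-[2-bromo-4-methoxy-6-(triisopropylsilyloxy)phenyl]-5-(tert-butyldimethylsilyloxy)-1,7-bis[4-(triisopropylsilyloxy)phenyl]heptan-1-one
Product: 17 (1R,3R,5R)-3-[2-bromo-4-methoxy-6-(triisopropylsilyloxy)phenyl]-5-(tert-butyldimethylsilyloxy)-1,7-bis[4-(triisopropylsilyloxy)phenyl]heptan-1-ol
Conditions: (S)-Me-CBS [(3aS)-1-methyl-3,3-diphenyltetrahydro-1H,3H-pyrrolo[1,2-c][1,3,2]oxazaborole] (20 mol %), BH3·SMe2, THF, −20 °C; MeOH quench
Reagents that add atoms: none
Why: Corey–Bakshi–Shibata reduction of an aryl alkyl ketone: the (S)-oxazaborolidine–borane complex delivers hydride to the face that gives the (R)-benzylic alcohol (aryl as the large group), and this reagent control overrides the weak bias of the remote C4 centre.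

Step 13
Reactants: 11 4-(triisopropylsilyloxy)benzaldehyde
Product: 18 (E)-N-methoxy-N-methyl-3-[4-(triisopropylsilyloxy)phenyl]prop-2-enamide
Conditions: (EtO)2P(O)CH2C(O)N(OMe)Me, NaH, THF, 0 °C → rt
Reagents that add atoms: diethyl [2-(methoxy(methyl)amino)-2-oxoethyl]phosphonate, CCOP(=O)(CC(=O)N(C)OC)OCC
Why: Horner–Wadsworth–Emmons olefination with a stabilised phosphonate anion gives the (E)-configured Weinreb enamide.

Step 14
Reactants: 17 (1R,3R,5R)-3-[2-bromo-4-methoxy-6-(triisopropylsilyloxy)phenyl]-5-(tert-butyldimethylsilyloxy)-1,7-bis[4-(triisopropylsilyloxy)phenyl]heptan-1-ol; 18 (E)-N-methoxy-N-methyl-3-[4-(triisopropylsilyloxy)phenyl]prop-2-enamide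
Product: 21 (E)-1-[(2R,4R)-4-{(2R)-2-(tert-butyldimethylsilyloxy)-4-[4-(triisopropylsilyloxy)phenyl]butyl}-7-methoxy-5-(triisopropylsilyloxy)-2-[4-(triisopropylsilyloxy)phenyl]-3,4-dihydro-2H-chromen-8-yl]-3-[4-(triisopropylsilyloxy)phenyl]prop-2-en-1-one, via aryne alkoxide 19 (not isolated), via C8 aryllithium 20 (not isolated)
Conditions: LiTMP (lithium 2,2,6,6-tetramethylpiperidide, from 2,2,6,6-tetramethylpiperidine and n-BuLi; 3.2 equiv), THF, −78 → −30 °C; then 18 (2.5 equiv), −78 → 0 °C; aq NH4Cl
Reagents that add atoms: lithium 2,2,6,6-tetramethylpiperidide, CC1(C)CCCC(C)(C)N1[Li] (lithium of intermediates 19 and 20 only)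
Why: LiTMP first deprotonates the C2 hydroxyl and then C8–H, the only ring hydrogen ortho to bromine and further acidified by the C7 methoxy group; on warming the ortho-bromoaryllithium loses LiBr to give the C8–C8a aryne 19. The tethered lithium alkoxide adds in the plane of the aryne to the proximal carbon C8a, forming O1–C8a and closing the six-membered pyran ring in an exo-dig sense (the aryne bond lies outside the new ring), which leaves the C8 aryllithium 20 stabilised by the flanking methoxy and ring oxygens. After recooling, 20 adds 1,2 to the Weinreb amide 18 to give an N,O-chelated tetrahedral adduct that releases the enone only on work-up, so over-addition and conjugate addition are avoided and the C8–carbonyl bond is formed. The closest known reaction type is the intramolecular alkoxide–aryne cyclisation to chromans with trapping of the resulting aryllithium by an electrophile in the same flask. No stereocentre is created: the C2–O bond is never broken, so C2 enters the ring with retention, C4 and C2' are spectators, and the 2,4-trans relationship is fixed by the earlier reagent-controlled steps and not by ring thermodynamics. Three selectivities are needed: aryne formation at C8–C8a only (secured by the bromine position, the single ortho hydrogen and the poor directing ability of the bulky silyloxy group at C5, which keeps the base away from C6); oxygen attack at C8a and not C8 (secured by the three-atom tether and reinforced by the methoxy group, which polarises the aryne toward attack at the distal carbon); and cyclisation through the C2 oxygen only (secured by the silyl ether on the C2' oxygen, which could otherwise close an isomeric six-membered ring).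

Step 15
Reactants: 21 (E)-1-[(2R,4R)-4-{(2R)-2-(tert-butyldimethylsilyloxy)-4-[4-(triisopropylsilyloxy)phenyl]butyl}-7-methoxy-5-(triisopropylsilyloxy)-2-[4-(triisopropylsilyloxy)phenyl]-3,4-dihydro-2H-chromen-8-yl]-3-[4-(triisopropylsilyloxy)phenyl]prop-2-en-1-one
Product: 22 (E)-1-[(2R,4S)-5-hydroxy-4-[(2R)-2-hydroxy-4-(4-hydroxyphenyl)butyl]-2-(4-hydroxyphenyl)-7-methoxy-3,4-dihydro-2H-chromen-8-yl]-3-(4-hydroxyphenyl)prop-2-en-1-one (CNP0102599.2)
Conditions: TBAF (10 equiv), AcOH (10 equiv), THF, 0 °C → rt
Reagents that add atoms: none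
Why: Fluoride desilylation of four aryl silyl ethers and one secondary alkyl silyl ether; acetic acid buffers the medium so that no phenoxide can open the C2–O1 bond through a quinone methide and the chalcone is not attacked.

## Compound list

1 | 2-bromo-4,6-dimethoxybenzaldehyde | COc1cc(OC)c(C=O)c(Br)c1 | starting material
2 | 2-bromo-6-hydroxy-4-methoxybenzaldehyde | COc1cc(O)c(C=O)c(Br)c1 | intermediate
3 | 2-bromo-4-methoxy-6-(triisopropylsilyloxy)benzaldehyde | COc1cc(O[Si](C(C)C)(C(C)C)C(C)C)c(C=O)c(Br)c1 | intermediate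
4 | 2-{2-[2-bromo-4-methoxy-6-(triisopropylsilyloxy)phenyl]ethenyl}-1,3-dioxolane (E/Z mixture) | COc1cc(O[Si](C(C)C)(C(C)C)C(C)C)c(C=CC2OCCO2)c(Br)c1 | intermediate (not isolated)
5 | (E)-3-[2-bromo-4-methoxy-6-(triisopropylsilyloxy)phenyl]prop-2-enal | COc1cc(O[Si](C(C)C)(C(C)C)C(C)C)c(/C=C/C=O)c(Br)c1 | intermediate
6 | 4'-hydroxyacetophenone | CC(=O)c1ccc(O)cc1 | starting material
7 | 1-[4-(triisopropylsilyloxy)phenyl]ethan-1-one | CC(=O)c1ccc(O[Si](C(C)C)(C(C)C)C(C)C)cc1 | intermediate
8 | trimethyl({1-[4-(triisopropylsilyloxy)phenyl]ethenyl}oxy)silane | C=C(O[Si](C)(C)C)c1ccc(O[Si](C(C)C)(C(C)C)C(C)C)cc1 | intermediate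
9 | (3S)-3-[2-bromo-4-methoxy-6-(triisopropylsilyloxy)phenyl]-5-oxo-5-[4-(triisopropylsilyloxy)phenyl]pentanal | COc1cc(O[Si](C(C)C)(C(C)C)C(C)C)c(c(Br)c1)[C@H](CC(=O)c1ccc(O[Si](C(C)C)(C(C)C)C(C)C)cc1)CC=O | intermediate
10 | 4-hydroxybenzaldehyde | O=Cc1ccc(O)cc1 | starting material
11 | 4-(triisopropylsilyloxy)benzaldehyde | O=Cc1ccc(O[Si](C(C)C)(C(C)C)C(C)C)cc1 | intermediate
12 | (4-ethynylphenoxy)triisopropylsilane | C#Cc1ccc(O[Si](C(C)C)(C(C)C)C(C)C)cc1 | intermediate
13 | methyl{[4-(triisopropylsilyloxy)phenyl]ethynyl}zinc | C[Zn]C#Cc1ccc(O[Si](C(C)C)(C(C)C)C(C)C)cc1 | intermediate (not isolated)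
14 | (3S,5S)-3-[2-bromo-4-methoxy-6-(triisopropylsilyloxy)phenyl]-5-hydroxy-1,7-bis[4-(triisopropylsilyloxy)phenyl]hept-6-yn-1-one | COc1cc(O[Si](C(C)C)(C(C)C)C(C)C)c(c(Br)c1)[C@H](CC(=O)c1ccc(O[Si](C(C)C)(C(C)C)C(C)C)cc1)C[C@H](O)C#Cc1ccc(O[Si](C(C)C)(C(C)C)C(C)C)cc1 | intermediate
15 | (3S,5S)-3-[2-bromo-4-methoxy-6-(triisopropylsilyloxy)phenyl]-5-(tert-butyldimethylsilyloxy)-1,7-bis[4-(triisopropylsilyloxy)phenyl]hept-6-yn-1-one | COc1cc(O[Si](C(C)C)(C(C)C)C(C)C)c(c(Br)c1)[C@H](CC(=O)c1ccc(O[Si](C(C)C)(C(C)C)C(C)C)cc1)C[C@H](O[Si](C)(C)C(C)(C)C)C#Cc1ccc(O[Si](C(C)C)(C(C)C)C(C)C)cc1 | intermediate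
16 | (3S,5R)-3-[2-bromo-4-methoxy-6-(triisopropylsilyloxy)phenyl]-5-(tert-butyldimethylsilyloxy)-1,7-bis[4-(triisopropylsilyloxy)phenyl]heptan-1-one | COc1cc(O[Si](C(C)C)(C(C)C)C(C)C)c(c(Br)c1)[C@H](CC(=O)c1ccc(O[Si](C(C)C)(C(C)C)C(C)C)cc1)C[C@H](O[Si](C)(C)C(C)(C)C)CCc1ccc(O[Si](C(C)C)(C(C)C)C(C)C)cc1 | intermediate
17 | (1R,3R,5R)-3-[2-bromo-4-methoxy-6-(triisopropylsilyloxy)phenyl]-5-(tert-butyldimethylsilyloxy)-1,7-bis[4-(triisopropylsilyloxy)phenyl]heptan-1-ol | COc1cc(O[Si](C(C)C)(C(C)C)C(C)C)c(c(Br)c1)[C@H](C[C@@H](O)c1ccc(O[Si](C(C)C)(C(C)C)C(C)C)cc1)C[C@H](O[Si](C)(C)C(C)(C)C)CCc1ccc(O[Si](C(C)C)(C(C)C)C(C)C)cc1 | intermediate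
18 | (E)-N-methoxy-N-methyl-3-[4-(triisopropylsilyloxy)phenyl]prop-2-enamide | CON(C)C(=O)/C=C/c1ccc(O[Si](C(C)C)(C(C)C)C(C)C)cc1 | intermediate
19 | lithium alkoxide of 17 in which bromine and C8–H are lost and C8–C8a is an aryne bond | [Li+].COC1=CC(O[Si](C(C)C)(C(C)C)C(C)C)=C(C#C1)[C@H](C[C@@H]([O-])c1ccc(O[Si](C(C)C)(C(C)C)C(C)C)cc1)C[C@H](O[Si](C)(C)C(C)(C)C)CCc1ccc(O[Si](C(C)C)(C(C)C)C(C)C)cc1 | intermediate (not isolated)
20 | {(2R,4R)-4-{(2R)-2-(tert-butyldimethylsilyloxy)-4-[4-(triisopropylsilyloxy)phenyl]butyl}-7-methoxy-5-(triisopropylsilyloxy)-2-[4-(triisopropylsilyloxy)phenyl]-3,4-dihydro-2H-chromen-8-yl}lithium | COc1cc(O[Si](C(C)C)(C(C)C)C(C)C)c2c(c1[Li])O[C@@H](c1ccc(O[Si](C(C)C)(C(C)C)C(C)C)cc1)C[C@@H]2C[C@H](O[Si](C)(C)C(C)(C)C)CCc1ccc(O[Si](C(C)C)(C(C)C)C(C)C)cc1 | intermediate (not isolated)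
21 | (E)-1-[(2R,4R)-4-{(2R)-2-(tert-butyldimethylsilyloxy)-4-[4-(triisopropylsilyloxy)phenyl]butyl}-7-methoxy-5-(triisopropylsilyloxy)-2-[4-(triisopropylsilyloxy)phenyl]-3,4-dihydro-2H-chromen-8-yl]-3-[4-(triisopropylsilyloxy)phenyl]prop-2-en-1-one | COc1cc(O[Si](C(C)C)(C(C)C)C(C)C)c2c(c1C(=O)/C=C/c1ccc(O[Si](C(C)C)(C(C)C)C(C)C)cc1)O[C@@H](c1ccc(O[Si](C(C)C)(C(C)C)C(C)C)cc1)C[C@@H]2C[C@H](O[Si](C)(C)C(C)(C)C)CCc1ccc(O[Si](C(C)C)(C(C)C)C(C)C)cc1 | intermediate
22 | (E)-1-[(2R,4S)-5-hydroxy-4-[(2R)-2-hydroxy-4-(4-hydroxyphenyl)butyl]-2-(4-hydroxyphenyl)-7-methoxy-3,4-dihydro-2H-chromen-8-yl]-3-(4-hydroxyphenyl)prop-2-en-1-one | COc1cc(O)c2c(c1C(=O)/C=C/c1ccc(O)cc1)O[C@@H](c1ccc(O)cc1)C[C@@H]2C[C@H](O)CCc1ccc(O)cc1 | target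

## Step count and least certain steps

Total: 15 steps. Longest linear sequence: 10 steps (steps 1, 2, 3, 6, 9, 10, 11, 12, 14, 15). The minor enantiomer carried from step 6 becomes a diastereomer after steps 9 and 12 and should be removable by chromatography.

Step 14 (key step). Most likely to go wrong: the C8 aryllithium may be lost by proton transfer from tetramethylpiperidine, or acylation of this doubly ortho-substituted anion may be incomplete; competing metalation at C6 with silyl migration is a lesser concern. The fallback runs from 17 back to 21 and separates ring closure from acylation. Intramolecular Buchwald–Hartwig etherification of 17 (Pd(OAc)2, 2-(di-tert-butylphosphino)-1,1'-binaphthyl, Cs2CO3, toluene, 70 °C) would close O1–C8a with retention at C2 and give the C8-unsubstituted chroman tert-butyl{[(2R)-1-{(2R,4R)-7-methoxy-5-(triisopropylsilyloxy)-2-[4-(triisopropylsilyloxy)phenyl]-3,4-dihydro-2H-chromen-4-yl}-4-[4-(triisopropylsilyloxy)phenyl]butan-2-yl]oxy}dimethylsilane F1. Directed ortho-lithiation of F1 at C8, between O1 and the methoxy oxygen (n-BuLi, N,N,N',N'-tetramethylethylenediamine, THF, 0 °C), followed by 18 at −78 °C, returns to 21.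

Step 6. Most likely to go wrong: conjugate addition to the doubly ortho-substituted, electron-rich enal may be so slow that hydrolysis of the silyl enol ether outruns C–C bond formation, or the twisted aryl group may erode facial discrimination; the sense of induction rests on a model and must be confirmed. The fallback runs from 5 back to 9 and uses an anionic malonate nucleophile. Diallyl malonate with (R)-α,α-diphenylprolinol trimethylsilyl ether (10 mol %) in EtOH should add to 5 and give diallyl 2-{(1S)-1-[2-bromo-4-methoxy-6-(triisopropylsilyloxy)phenyl]-3-oxopropyl}propanedioate F2. NaBH4 in MeOH at 0 °C, then p-toluenesulfonic acid (cat.) in toluene, would reduce the aldehyde and close the lactone to allyl (4S)-4-[2-bromo-4-methoxy-6-(triisopropylsilyloxy)phenyl]-2-oxooxane-3-carboxylate F3. Pd(PPh3)4 and morpholine in THF at rt, then toluene at 90 °C, would remove the allyl ester and decarboxylate to (4S)-4-[2-bromo-4-methoxy-6-(triisopropylsilyloxy)phenyl]oxan-2-one F4. 4-Bromophenol would be silylated (TIPSCl, imidazole) to (4-bromophenoxy)triisopropylsilane F5, whose aryllithium (n-BuLi, THF, −78 °C) should add once to F4 at −78 °C to give (3S)-3-[2-bromo-4-methoxy-6-(triisopropylsilyloxy)phenyl]-5-hydroxy-1-[4-(triisopropylsilyloxy)phenyl]pentan-1-one F6. Dess–Martin oxidation of the primary alcohol of F6 returns to 9.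

Step 9. Most likely to go wrong: enantiofacial control may erode on an aldehyde without α-branching, zinc-enolate aldol chemistry of the aldehyde or the aryl ketone may compete with the slow alkynyl transfer, and the hydroxy ketone may partly close to a lactol. The fallback runs from 9 back to 16 and transfers the saturated arm as an sp3 organozinc reagent, so that no alkyne has to be reduced. 4-(2-Bromoethyl)phenol would be silylated (TIPSCl, imidazole, CH2Cl2) to [4-(2-bromoethyl)phenoxy]triisopropylsilane F7. Zinc insertion (Zn dust activated with BrCH2CH2Br and Me3SiCl, LiCl, THF, 50 °C) should give bromo{2-[4-(triisopropylsilyloxy)phenyl]ethyl}zinc F8, and Me3SiCH2Li at −78 °C would convert it into the mixed diorganozinc {2-[4-(triisopropylsilyloxy)phenyl]ethyl}[(trimethylsilyl)methyl]zinc F9, in which the trimethylsilylmethyl group does not transfer; THF is exchanged for toluene and the lithium halides are filtered off. Addition of F9 to 9 with Ti(OiPr)4 and (1S,2S)-1,2-bis(trifluoromethanesulfonamido)cyclohexane (8 mol %) in toluene at −20 °C should deliver the alkyl group to one aldehyde face under catalyst control, leave the aryl ketone alone and give (3S,5R)-3-[2-bromo-4-methoxy-6-(triisopropylsilyloxy)phenyl]-5-hydroxy-1,7-bis[4-(triisopropylsilyloxy)phenyl]heptan-1-one F10. TBSCl and imidazole on F10 return to 16.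

Step 11. Most likely to go wrong: hydrogenolysis of the aryl C–Br bond or partial reduction of the aryl ketone may set in before the alkyne is fully saturated, or the reduction may stall at the cis-alkene beside the bulky silyl ether. The fallback runs from 15 back to 17, reverses the order of the two reductions and replaces metal-catalysed hydrogenation by diimide. Corey–Bakshi–Shibata reduction of 15 with catecholborane as the hydride source ((S)-Me-CBS, toluene, −78 °C), which does not hydroborate the alkyne, should give (1R,3R,5S)-3-[2-bromo-4-methoxy-6-(triisopropylsilyloxy)phenyl]-5-(tert-butyldimethylsilyloxy)-1,7-bis[4-(triisopropylsilyloxy)phenyl]hept-6-yn-1-ol F11. Diimide generated from 2-nitrobenzenesulfonylhydrazide and Et3N in CH2Cl2 at rt, added in portions, is inert to aryl bromides and, with the ketone already reduced, has no carbonyl to condense with; it should saturate the alkyne of F11 and return to 17.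

Step 15. Most likely to go wrong: cleavage of the secondary tert-butyldimethylsilyl ether may be incomplete under buffered fluoride, and forcing it with stronger base or acid could open the C2–O1 bond and equilibrate toward the more stable 2,4-cis chroman. The fallback runs from 14 back to 22 and changes the protecting group on the C2' oxygen. TESCl and imidazole on 14 would give (3S,5S)-3-[2-bromo-4-methoxy-6-(triisopropylsilyloxy)phenyl]-5-(triethylsilyloxy)-1,7-bis[4-(triisopropylsilyloxy)phenyl]hept-6-yn-1-one F12. Hydrogenation as in step 11 would give (3S,5R)-3-[2-bromo-4-methoxy-6-(triisopropylsilyloxy)phenyl]-5-(triethylsilyloxy)-1,7-bis[4-(triisopropylsilyloxy)phenyl]heptan-1-one F13, and Corey–Bakshi–Shibata reduction as in step 12 would give (1R,3R,5R)-3-[2-bromo-4-methoxy-6-(triisopropylsilyloxy)phenyl]-5-(triethylsilyloxy)-1,7-bis[4-(triisopropylsilyloxy)phenyl]heptan-1-ol F14. The aryne cyclisation and acylation with 18 as in step 14 would give (E)-1-[(2R,4R)-7-methoxy-4-{(2R)-2-(triethylsilyloxy)-4-[4-(triisopropylsilyloxy)phenyl]butyl}-5-(triisopropylsilyloxy)-2-[4-(triisopropylsilyloxy)phenyl]-3,4-dihydro-2H-chromen-8-yl]-3-[4-(triisopropylsilyloxy)phenyl]prop-2-en-1-one F15. All silyl groups of F15 should leave under TBAF/AcOH at 0 °C to give 22.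

Further compounds

F1 | step 14 | tert-butyl{[(2R)-1-{(2R,4R)-7-methoxy-5-(triisopropylsilyloxy)-2-[4-(triisopropylsilyloxy)phenyl]-3,4-dihydro-2H-chromen-4-yl}-4-[4-(triisopropylsilyloxy)phenyl]butan-2-yl]oxy}dimethylsilane | COc1cc(O[Si](C(C)C)(C(C)C)C(C)C)c2c(c1)O[C@@H](c1ccc(O[Si](C(C)C)(C(C)C)C(C)C)cc1)C[C@@H]2C[C@H](O[Si](C)(C)C(C)(C)C)CCc1ccc(O[Si](C(C)C)(C(C)C)C(C)C)cc1
F2 | step 6 | diallyl 2-{(1S)-1-[2-bromo-4-methoxy-6-(triisopropylsilyloxy)phenyl]-3-oxopropyl}propanedioate | COc1cc(O[Si](C(C)C)(C(C)C)C(C)C)c(c(Br)c1)[C@H](C(C(=O)OCC=C)C(=O)OCC=C)CC=O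
F3 | step 6 | allyl (4S)-4-[2-bromo-4-methoxy-6-(triisopropylsilyloxy)phenyl]-2-oxooxane-3-carboxylate (C3 epimers) | COc1cc(O[Si](C(C)C)(C(C)C)C(C)C)c(c(Br)c1)[C@@H]1C(C(=O)OCC=C)C(=O)OCC1
F4 | step 6 | (4S)-4-[2-bromo-4-methoxy-6-(triisopropylsilyloxy)phenyl]oxan-2-one | COc1cc(O[Si](C(C)C)(C(C)C)C(C)C)c(c(Br)c1)[C@@H]1CC(=O)OCC1
F5 | step 6 | (4-bromophenoxy)triisopropylsilane | Brc1ccc(O[Si](C(C)C)(C(C)C)C(C)C)cc1
F6 | step 6 | (3S)-3-[2-bromo-4-methoxy-6-(triisopropylsilyloxy)phenyl]-5-hydroxy-1-[4-(triisopropylsilyloxy)phenyl]pentan-1-one | COc1cc(O[Si](C(C)C)(C(C)C)C(C)C)c(c(Br)c1)[C@H](CC(=O)c1ccc(O[Si](C(C)C)(C(C)C)C(C)C)cc1)CCO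
F7 | step 9 | [4-(2-bromoethyl)phenoxy]triisopropylsilane | BrCCc1ccc(O[Si](C(C)C)(C(C)C)C(C)C)cc1
F8 | step 9 | bromo{2-[4-(triisopropylsilyloxy)phenyl]ethyl}zinc | Br[Zn]CCc1ccc(O[Si](C(C)C)(C(C)C)C(C)C)cc1
F9 | step 9 | {2-[4-(triisopropylsilyloxy)phenyl]ethyl}[(trimethylsilyl)methyl]zinc | C[Si](C)(C)C[Zn]CCc1ccc(O[Si](C(C)C)(C(C)C)C(C)C)cc1
F10 | step 9 | (3S,5R)-3-[2-bromo-4-methoxy-6-(triisopropylsilyloxy)phenyl]-5-hydroxy-1,7-bis[4-(triisopropylsilyloxy)phenyl]heptan-1-one | COc1cc(O[Si](C(C)C)(C(C)C)C(C)C)c(c(Br)c1)[C@H](CC(=O)c1ccc(O[Si](C(C)C)(C(C)C)C(C)C)cc1)C[C@H](O)CCc1ccc(O[Si](C(C)C)(C(C)C)C(C)C)cc1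
F11 | step 11 | (1R,3R,5S)-3-[2-bromo-4-methoxy-6-(triisopropylsilyloxy)phenyl]-5-(tert-butyldimethylsilyloxy)-1,7-bis[4-(triisopropylsilyloxy)phenyl]hept-6-yn-1-ol | COc1cc(O[Si](C(C)C)(C(C)C)C(C)C)c(c(Br)c1)[C@H](C[C@@H](O)c1ccc(O[Si](C(C)C)(C(C)C)C(C)C)cc1)C[C@H](O[Si](C)(C)C(C)(C)C)C#Cc1ccc(O[Si](C(C)C)(C(C)C)C(C)C)cc1
F12 | step 15 | (3S,5S)-3-[2-bromo-4-methoxy-6-(triisopropylsilyloxy)phenyl]-5-(triethylsilyloxy)-1,7-bis[4-(triisopropylsilyloxy)phenyl]hept-6-yn-1-one | COc1cc(O[Si](C(C)C)(C(C)C)C(C)C)c(c(Br)c1)[C@H](CC(=O)c1ccc(O[Si](C(C)C)(C(C)C)C(C)C)cc1)C[C@H](O[Si](CC)(CC)CC)C#Cc1ccc(O[Si](C(C)C)(C(C)C)C(C)C)cc1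
F13 | step 15 | (3S,5R)-3-[2-bromo-4-methoxy-6-(triisopropylsilyloxy)phenyl]-5-(triethylsilyloxy)-1,7-bis[4-(triisopropylsilyloxy)phenyl]heptan-1-one | COc1cc(O[Si](C(C)C)(C(C)C)C(C)C)c(c(Br)c1)[C@H](CC(=O)c1ccc(O[Si](C(C)C)(C(C)C)C(C)C)cc1)C[C@H](O[Si](CC)(CC)CC)CCc1ccc(O[Si](C(C)C)(C(C)C)C(C)C)cc1
F14 | step 15 | (1R,3R,5R)-3-[2-bromo-4-methoxy-6-(triisopropylsilyloxy)phenyl]-5-(triethylsilyloxy)-1,7-bis[4-(triisopropylsilyloxy)phenyl]heptan-1-ol | COc1cc(O[Si](C(C)C)(C(C)C)C(C)C)c(c(Br)c1)[C@H](C[C@@H](O)c1ccc(O[Si](C(C)C)(C(C)C)C(C)C)cc1)C[C@H](O[Si](CC)(CC)CC)CCc1ccc(O[Si](C(C)C)(C(C)C)C(C)C)cc1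
F15 | step 15 | (E)-1-[(2R,4R)-7-methoxy-4-{(2R)-2-(triethylsilyloxy)-4-[4-(triisopropylsilyloxy)phenyl]butyl}-5-(triisopropylsilyloxy)-2-[4-(triisopropylsilyloxy)phenyl]-3,4-dihydro-2H-chromen-8-yl]-3-[4-(triisopropylsilyloxy)phenyl]prop-2-en-1-one | COc1cc(O[Si](C(C)C)(C(C)C)C(C)C)c2c(c1C(=O)/C=C/c1ccc(O[Si](C(C)C)(C(C)C)C(C)C)cc1)O[C@@H](c1ccc(O[Si](C(C)C)(C(C)C)C(C)C)cc1)C[C@@H]2C[C@H](O[Si](CC)(CC)CC)CCc1ccc(O[Si](C(C)C)(C(C)C)C(C)C)cc1
A1 | alternative 1 | (E)-1-{3-[(1R,3S,5R)-1,5-bis(tert-butyldimethylsilyloxy)-1,7-bis[4-(methoxymethoxy)phenyl]heptan-3-yl]-2,6-dihydroxy-4-(methoxymethoxy)phenyl}-3-[4-(methoxymethoxy)phenyl]prop-2-en-1-one | O=C(/C=C/c1ccc(OCOC)cc1)c1c(O)cc(OCOC)c(c1O)[C@H](C[C@@H](O[Si](C)(C)C(C)(C)C)c1ccc(OCOC)cc1)C[C@H](O[Si](C)(C)C(C)(C)C)CCc1ccc(OCOC)cc1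
A2 | alternative 1 | 3-[(1R,3S,5R)-1,5-bis(tert-butyldimethylsilyloxy)-1,7-bis[4-(methoxymethoxy)phenyl]heptan-3-yl]-4-(methoxymethoxy)-6-{(E)-4-[4-(methoxymethoxy)phenyl]-2-oxobut-3-en-1-yl}-2H-pyran-2-one | O=C1OC(CC(=O)/C=C/c2ccc(OCOC)cc2)=CC(OCOC)=C1[C@H](C[C@@H](O[Si](C)(C)C(C)(C)C)c1ccc(OCOC)cc1)C[C@H](O[Si](C)(C)C(C)(C)C)CCc1ccc(OCOC)cc1
A3 | alternative 2 | (4S)-4-{(E)-4-[4-(benzyloxy)phenyl]-2-oxobut-3-en-1-yl}-5-hydroxy-7-methoxy-3,4-dihydro-2H-chromen-2-one | COc1cc(O)c2c(c1)OC(=O)C[C@@H]2CC(=O)/C=C/c1ccc(OCc3ccccc3)cc1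
A4 | alternative 2 | (3R)-2-{(E)-3-[4-(benzyloxy)phenyl]prop-2-enoyl}-3-(2,6-dihydroxy-4-methoxyphenyl)cyclobutan-1-one (C2 epimerisable) | O=C1C[C@@H](c2c(O)cc(OC)cc2O)C1C(=O)/C=C/c1ccc(OCc2ccccc2)cc1
A5 | alternative 3 | (2R,4R)-4-{(2R)-2-(tert-butyldimethylsilyloxy)-4-[4-(triisopropylsilyloxy)phenyl]butyl}-7-methoxy-2-[4-(triisopropylsilyloxy)phenyl]-3,4-dihydro-2H-chromen-5-ol | COc1cc(O)c2c(c1)O[C@@H](c1ccc(O[Si](C(C)C)(C(C)C)C(C)C)cc1)C[C@@H]2C[C@H](O[Si](C)(C)C(C)(C)C)CCc1ccc(O[Si](C(C)C)(C(C)C)C(C)C)cc1
A6 | alternative 3 | 2-diazo-1-{(2R,4R)-4-{(2R)-2-(tert-butyldimethylsilyloxy)-4-[4-(triisopropylsilyloxy)phenyl]butyl}-2-[4-(triisopropylsilyloxy)phenyl]-3,4-dihydro-2H-pyran-6-yl}ethan-1-one | [N-]=[N+]=CC(=O)C1=C[C@@H](C[C@H](O[Si](C)(C)C(C)(C)C)CCc2ccc(O[Si](C(C)C)(C(C)C)C(C)C)cc2)C[C@H](c2ccc(O[Si](C(C)C)(C(C)C)C(C)C)cc2)O1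
A7 | alternative 3 | methoxyethyne | COC#C
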